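**Plan**

1. Retrosynthesis: the angelate C3–O bond and the C11–O aryl ether are cut first. C7=C8 is traced back to a C6=C7 olefin with a silyl group on C8 (an allylsilane). The C8–C9 and C5–C10 bonds are then cut together (retro-Diels–Alder), and the open chain is cut at C1–C2 (vinylogous aldol) and C5=C6 (olefination).
2. Enabling feature: ring B (C5–C6–C7–C8–C9–C10) is a cyclohexene whose C9–C10 edge carries C11, which can be raised to an activating formyl group, and C10 is tied to C5 by the four-carbon chain C1–C4 of ring A. Moving C7=C8 to C6=C7 exposes the Diels–Alder retron; a silyl group on C8 brings the double bond back afterwards.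
3. Forward: (S)-pantolactone supplies C2–C5 with the gem-dimethyl group, a Horner–Wadsworth–Emmons reaction adds C6–C8 and C12, and a vinylogous Mukaiyama aldol adds C1, C9–C11 and C15. Rings A and B then close together in one intramolecular Diels–Alder step, followed by reduction, desilylation, etherification, oxidation, deprotection and acylation.
4. Stereochemistry: C3 comes from (S)-pantolactone. C2 is a temporary centre set by chelation-controlled aldol; with C3 it fixes the chair of the tether and hence the absolute sense at C5 and C10. The E-dienophile fixes C9 relative to C10, endo addition gives the trans ring fusion, and the Z-alkene comes from angelic acid.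

Key step: step 12

Remark: locants in names and discussion follow drimane numbering only as a map (C1–C10 decalin, ring A = C1–C5/C10, ring B = C5–C10, C11 = CH2O on C9, C12 = CH3 on C8, C13/C14 = CH3 groups on C4, C15 = CH3 on C10), also for the corresponding carbons of open-chain precursors; configurations are given by CIP descriptors and SMILES.
Remark: (S)-pantolactone, (dimethylphenylsilyl)boronic acid pinacol ester, ethyl but-2-ynoate, 3-methylbut-2-enal, umbelliferone and angelic acid are taken as commercial.

**Route**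

Step 1
Reactants: 1 (S)-pantolactone
Product: 2 (3S)-4,4-dimethyl-3-(naphthalen-2-ylmethoxy)oxolan-2-one
Conditions: 2-(bromomethyl)naphthalene, Ag2O, 4 Å molecular sieves, Et2O, rt, dark
Reagents that add atoms: 2-(bromomethyl)naphthalene, BrCc1ccc2ccccc2c1
Why: Ag2O-assisted O-alkylation (Williamson-type etherification under non-basic conditions) caps the C3 hydroxyl as a 2-naphthylmethyl ether, a group that can chelate in step 11, survives the acid of step 14 and is removed oxidatively in step 17, while the base-sensitive C3 stereocentre next to the lactone carbonyl is left untouched.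

Step 2
Reactants: 2 (3S)-4,4-dimethyl-3-(naphthalen-2-ylmethoxy)oxolan-2-one
Product: 3 (2S)-4-hydroxy-N-methoxy-N,3,3-trimethyl-2-(naphthalen-2-ylmethoxy)butanamide
Conditions: MeNH(OMe)·HCl, Me3Al, CH2Cl2, 0 °C → rt
Reagents that add atoms: N,O-dimethylhydroxylamine hydrochloride, CNOC.Cl
Why: Aminolysis of the lactone by the aluminium amide formed in the flask (Weinreb amide formation) opens the ring at the acyl C–O bond, freeing the neopentyl C5 alcohol and leaving C2 at a level that can later be reduced cleanly to the aldehyde; C3 is not touched.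

Step 3
Reactants: 3 (2S)-4-hydroxy-N-methoxy-N,3,3-trimethyl-2-(naphthalen-2-ylmethoxy)butanamide
Product: 4 (2S)-N-methoxy-N,3,3-trimethyl-2-(naphthalen-2-ylmethoxy)-4-oxobutanamide
Conditions: Dess–Martin periodinane, pyridine, CH2Cl2, 0 °C → rt
Reagents that add atoms: none
Why: Dess–Martin oxidation of the primary neopentyl alcohol gives the non-enolisable C5 aldehyde, the pyridine buffer suppressing acid-catalysed relactonisation of 3.

Step 4
Reactants: 5 ethyl but-2-ynoate
Product: 6 ethyl (2E)-3-[dimethyl(phenyl)silyl]but-2-enoate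
Conditions: PhMe2Si–B(pin), CuCl (5 mol %), NaOt-Bu (10 mol %), MeOH, THF, 0 °C → rt
Reagents that add atoms: (dimethylphenylsilyl)boronic acid pinacol ester, CC1(C)OB(OC1(C)C)[Si](C)(C)c1ccccc1
Why: Copper-catalysed conjugate silylation (protosilylation) of the ynoate proceeds by syn addition of a silylcopper species and stereoretentive protonation, which places silicon trans to the ester and so gives the E-alkene.

Step 5
Reactants: 6 ethyl (2E)-3-[dimethyl(phenyl)silyl]but-2-enoate
Product: 7 (2E)-3-[dimethyl(phenyl)silyl]but-2-en-1-ol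
Conditions: i-Bu2AlH (2.2 equiv), CH2Cl2, −78 °C; aq. potassium sodium tartrate
Reagents that add atoms: none
Why: 1,2-Reduction of the conjugated ester with the aluminium hydride gives the allylic alcohol without touching the vinylsilane or the alkene geometry.

Step 6
Reactants: 7 (2E)-3-[dimethyl(phenyl)silyl]but-2-en-1-ol
Product: 8 [(2E)-4-bromobut-2-en-2-yl]dimethyl(phenyl)silane
Conditions: CBr4, PPh3, CH2Cl2, 0 °C
Reagents that add atoms: carbon tetrabromide, BrC(Br)(Br)Br
Why: Appel bromination converts the primary allylic alcohol into the bromide under neutral conditions by direct displacement of the oxyphosphonium group, without allylic transposition.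

Step 7
Reactants: 8 [(2E)-4-bromobut-2-en-2-yl]dimethyl(phenyl)silane
Product: 9 diethyl {(2E)-3-[dimethyl(phenyl)silyl]but-2-en-1-yl}phosphonate
Conditions: P(OEt)3, neat, 120 °C
Reagents that add atoms: triethyl phosphite, CCOP(OCC)OCC
Why: Michaelis–Arbuzov reaction of the primary allylic bromide with the phosphite installs the phosphonate needed for the olefination.

Step 8
Reactants: 4 (2S)-N-methoxy-N,3,3-trimethyl-2-(naphthalen-2-ylmethoxy)-4-oxobutanamide; 9 diethyl {(2E)-3-[dimethyl(phenyl)silyl]but-2-en-1-yl}phosphonate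
Product: 11 (2S,4E,6E)-7-[dimethyl(phenyl)silyl]-N-methoxy-N,3,3-trimethyl-2-(naphthalen-2-ylmethoxy)octa-4,6-dienamide, via lithiated phosphonate 10 (not isolated)
Conditions: LiN(SiMe3)2 (slight deficit relative to 9), THF, −78 °C; then 4, −78 °C → rt
Reagents that add atoms: lithium bis(trimethylsilyl)amide, [Li+].C[Si](C)(C)[N-][Si](C)(C)C (its lithium is found only in 10)
Why: Horner–Wadsworth–Emmons olefination of the non-enolisable neopentyl aldehyde by the α-carbon of the allylic phosphonate anion (the γ-carbon is fully substituted) forms the C5=C6 bond as the E-alkene through reversible addition and syn elimination, and the slight deficit of a weakly basic stabilised anion spares the C3 stereocentre.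

Step 9
Reactants: 11 (2S,4E,6E)-7-[dimethyl(phenyl)silyl]-N-methoxy-N,3,3-trimethyl-2-(naphthalen-2-ylmethoxy)octa-4,6-dienamide
Product: 12 (2S,4E,6E)-7-[dimethyl(phenyl)silyl]-3,3-dimethyl-2-(naphthalen-2-ylmethoxy)octa-4,6-dienal
Conditions: i-Bu2AlH, THF, −78 °C; aq. potassium sodium tartrate
Reagents that add atoms: none
Why: Hydride reduction of the Weinreb amide stops at the aldehyde because the chelated tetrahedral aluminium adduct only collapses on work-up, and the low temperature keeps the α-alkoxy stereocentre C3 intact.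

Step 10
Reactants: 13 3-methylbut-2-enal
Product: 14 tert-butyl(dimethyl){[(1E)-3-methylbuta-1,3-dien-1-yl]oxy}silane
Conditions: t-BuMe2SiOTf, Et3N, Et2O, 0 °C → rt
Reagents that add atoms: tert-butyldimethylsilyl trifluoromethanesulfonate, CC(C)(C)[Si](C)(C)OS(=O)(=O)C(F)(F)F
Why: Soft enolisation of the enal (silyl triflate and amine) removes a γ-proton and traps the linear dienolate on oxygen, giving the silyl dienol ether as the vinylogous nucleophile.

Step 11
Reactants: 12 (2S,4E,6E)-7-[dimethyl(phenyl)silyl]-3,3-dimethyl-2-(naphthalen-2-ylmethoxy)octa-4,6-dienal; 14 tert-butyl(dimethyl){[(1E)-3-methylbuta-1,3-dien-1-yl]oxy}silane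
Product: 15 (2E,5S,6S,8E,10E)-11-[dimethyl(phenyl)silyl]-5-hydroxy-3,7,7-trimethyl-6-(naphthalen-2-ylmethoxy)dodeca-2,8,10-trienal
Conditions: TiCl4, CH2Cl2, −78 °C; aq. NaHCO3
Reagents that add atoms: none
Why: Chelation-controlled vinylogous Mukaiyama aldol addition: TiCl4 bridges the aldehyde oxygen and the C3 ether oxygen, the dienol ether attacks through its terminal carbon on the face opposite the quaternary C4, which sets drimane C2 (chain C5) as S (2,3-syn), and the new conjugated double bond forms as the E-isomer.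

Step 12
Reactants: 15 (2E,5S,6S,8E,10E)-11-[dimethyl(phenyl)silyl]-5-hydroxy-3,7,7-trimethyl-6-(naphthalen-2-ylmethoxy)dodeca-2,8,10-trienal
Product: 17 (2S,3S,5S,8R,9R,10R)-8-[dimethyl(phenyl)silyl]-2-hydroxy-3-(naphthalen-2-ylmethoxy)drim-6-en-11-al, via aluminium alkoxide 16 (not isolated)
Conditions: Me2AlCl (2.5 equiv), CH2Cl2, −78 → 0 °C; aq. potassium sodium tartrate
Reagents that add atoms: dimethylaluminium chloride, C[Al](C)Cl (its atoms are found only in 16)
Why: Me2AlCl turns the C2 hydroxyl into the aluminium alkoxide 16 and a further equivalent binds the formyl oxygen, lowering the LUMO of the enal so that the silyl diene (C5=C6–C7=C8) and the dienophile (C9=C10) combine in a concerted, asynchronous normal-demand [4+2] cycloaddition in which the C5–C10 bond is ahead of the C8–C9 bond; the closest known reaction type is the Lewis acid-promoted intramolecular Diels–Alder reaction of terminally activated 1,3,9-decatrienes, together with Diels–Alder reactions of 1-silyl dienes that give allylsilanes. Ring B is closed by the cycloaddition itself (both new bonds lie in it), and ring A is closed as the fused ring of a type 1 intramolecular Diels–Alder reaction when the C5–C10 bond forms, its tether C1–C4 lying in a chair. The trans ring fusion (C5 and C10) follows from the endo position of the aluminium-bound formyl group on the E-dienophile, which puts the C1 arm exo and the C10 methyl anti to H5; C9 follows from the E-geometry of the dienophile (C11 cis to the C10 methyl), and C8 from the E-silyl group lying outside, a centre that is erased in step 14 so that any Z-silyl isomer of the diene would converge on the same product. The absolute sense at C5, C9 and C10 is set by C3 and C2: only in the chair with the C3 naphthylmethoxy and the C2 aluminoxy groups both equatorial (gauche, and able to share one aluminium atom) does the C2 oxygen avoid a 1,3-diaxial clash with the axial methyl groups on C4 and C10, so the diene reaches one face of the dienophile only. The step needs endo over exo selectivity and this π-facial selectivity, which the Lewis acid and the trans-disposed C2/C3 oxygens secure, while the gem-dimethyl group at C4 favours the coiled reactive conformer and Me2AlCl scavenges protons that would otherwise desilylate the allylsilane.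

Step 13
Reactants: 17 (2S,3S,5S,8R,9R,10R)-8-[dimethyl(phenyl)silyl]-2-hydroxy-3-(naphthalen-2-ylmethoxy)drim-6-en-11-al
Product: 18 (2S,3S,5S,8R,9R,10R)-8-[dimethyl(phenyl)silyl]-3-(naphthalen-2-ylmethoxy)drim-6-ene-2,11-diol
Conditions: NaBH4, MeOH, 0 °C
Reagents that add atoms: none
Why: Borohydride reduction of the aldehyde to the primary alcohol is done before desilylation so that a β,γ-unsaturated aldehyde prone to conjugation and C9 epimerisation is never formed.

Step 14
Reactants: 18 (2S,3S,5S,8R,9R,10R)-8-[dimethyl(phenyl)silyl]-3-(naphthalen-2-ylmethoxy)drim-6-ene-2,11-diol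
Product: 19 (2S,3S,5S,9R,10R)-3-(naphthalen-2-ylmethoxy)drim-7-ene-2,11-diol
Conditions: CF3CO2H, CH2Cl2, 0 °C; then K2CO3, MeOH
Reagents that add atoms: none
Why: Acid-induced protodesilylation of the allylsilane (SE2′ reaction): the proton adds to C6 anti to the pseudoaxial C8–Si bond and loss of silicon places the double bond regiospecifically at C7=C8, removing the helper group and the temporary C8 stereocentre.

Step 15
Reactants: 19 (2S,3S,5S,9R,10R)-3-(naphthalen-2-ylmethoxy)drim-7-ene-2,11-diol; 20 umbelliferone (7-hydroxy-2H-chromen-2-one)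
Product: 21 7-{[(2S,3S,5S,9R,10R)-2-hydroxy-3-(naphthalen-2-ylmethoxy)drim-7-en-11-yl]oxy}-2H-chromen-2-one
Conditions: PPh3, diisopropyl azodicarboxylate, toluene, 0 °C → rt
Reagents that add atoms: none
Why: Mitsunobu etherification of the primary C11 alcohol with the acidic phenol; the equatorial C2 hydroxyl is not substituted because backside attack there would have to come along the axial direction that is blocked by the axial methyl groups on C4 and C10.

Step 16
Reactants: 21 7-{[(2S,3S,5S,9R,10R)-2-hydroxy-3-(naphthalen-2-ylmethoxy)drim-7-en-11-yl]oxy}-2H-chromen-2-one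
Product: 22 7-{[(3S,5S,9R,10R)-3-(naphthalen-2-ylmethoxy)-2-oxodrim-7-en-11-yl]oxy}-2H-chromen-2-one
Conditions: Dess–Martin periodinane, pyridine, CH2Cl2, rt
Reagents that add atoms: none
Why: Dess–Martin oxidation of the only free hydroxyl gives the C2 ketone and erases the temporary C2 stereocentre, which was needed only for steps 11 and 12.

Step 17
Reactants: 22 7-{[(3S,5S,9R,10R)-3-(naphthalen-2-ylmethoxy)-2-oxodrim-7-en-11-yl]oxy}-2H-chromen-2-one
Product: 23 7-{[(3S,5S,9R,10R)-3-hydroxy-2-oxodrim-7-en-11-yl]oxy}-2H-chromen-2-one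
Conditions: DDQ, CH2Cl2–pH 7 phosphate buffer, rt
Reagents that add atoms: none
Why: Oxidative cleavage of the 2-naphthylmethyl ether by DDQ (benzylic hydride abstraction, then hydrolysis of the oxocarbenium ion) frees the C3 hydroxyl with retention, since the C3–O bond is not broken.

Step 18
Reactants: 23 7-{[(3S,5S,9R,10R)-3-hydroxy-2-oxodrim-7-en-11-yl]oxy}-2H-chromen-2-one; 24 angelic acid ((2Z)-2-methylbut-2-enoic acid)
Product: 26 (3S,5S,9R,10R)-2-oxo-11-[(2-oxo-2H-chromen-7-yl)oxy]drim-7-en-3-yl (2Z)-2-methylbut-2-enoate (target), via mixed anhydride 25 (not isolated)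
Conditions: 24, 2,4,6-Cl3C6H2COCl, Et3N, toluene, rt; then 23, toluene, 80 °C
Reagents that add atoms: 2,4,6-trichlorobenzoyl chloride, O=C(Cl)c1c(Cl)cc(Cl)cc1Cl (its aroyl group is found only in 25)
Why: Yamaguchi-type esterification: the alcohol attacks the less hindered angeloyl carbonyl of the mixed anhydride, and the absence of a nucleophilic catalyst avoids the addition–elimination pathway that would turn the Z-alkene of the angelate into the E-isomer; C3 keeps its equatorial configuration.

**Compound list**

1 | (S)-pantolactone, (3S)-3-hydroxy-4,4-dimethyloxolan-2-one | CC1(C)COC(=O)[C@H]1O | starting material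
2 | (3S)-4,4-dimethyl-3-(naphthalen-2-ylmethoxy)oxolan-2-one | CC1(C)COC(=O)[C@H]1OCc1ccc2ccccc2c1 | intermediate
3 | (2S)-4-hydroxy-N-methoxy-N,3,3-trimethyl-2-(naphthalen-2-ylmethoxy)butanamide | CON(C)C(=O)[C@@H](OCc1ccc2ccccc2c1)C(C)(C)CO | intermediate
4 | (2S)-N-methoxy-N,3,3-trimethyl-2-(naphthalen-2-ylmethoxy)-4-oxobutanamide | CON(C)C(=O)[C@@H](OCc1ccc2ccccc2c1)C(C)(C)C=O | intermediate
5 | ethyl but-2-ynoate | CCOC(=O)C#CC | starting material
6 | ethyl (2E)-3-[dimethyl(phenyl)silyl]but-2-enoate | CCOC(=O)/C=C(\C)[Si](C)(C)c1ccccc1 | intermediate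
7 | (2E)-3-[dimethyl(phenyl)silyl]but-2-en-1-ol | OC/C=C(\C)[Si](C)(C)c1ccccc1 | intermediate
8 | [(2E)-4-bromobut-2-en-2-yl]dimethyl(phenyl)silane | BrC/C=C(\C)[Si](C)(C)c1ccccc1 | intermediate
9 | diethyl {(2E)-3-[dimethyl(phenyl)silyl]but-2-en-1-yl}phosphonate | CCOP(=O)(OCC)C/C=C(\C)[Si](C)(C)c1ccccc1 | intermediate
10 | lithium salt of 9 deprotonated at the carbon next to phosphorus | [Li+].CCOP(=O)(OCC)[CH-]/C=C(\C)[Si](C)(C)c1ccccc1 | intermediate (not isolated)
11 | (2S,4E,6E)-7-[dimethyl(phenyl)silyl]-N-methoxy-N,3,3-trimethyl-2-(naphthalen-2-ylmethoxy)octa-4,6-dienamide | CON(C)C(=O)[C@@H](OCc1ccc2ccccc2c1)C(C)(C)/C=C/C=C(\C)[Si](C)(C)c1ccccc1 | intermediate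
12 | (2S,4E,6E)-7-[dimethyl(phenyl)silyl]-3,3-dimethyl-2-(naphthalen-2-ylmethoxy)octa-4,6-dienal | O=C[C@@H](OCc1ccc2ccccc2c1)C(C)(C)/C=C/C=C(\C)[Si](C)(C)c1ccccc1 | intermediate
13 | 3-methylbut-2-enal | CC(C)=CC=O | starting material
14 | tert-butyl(dimethyl){[(1E)-3-methylbuta-1,3-dien-1-yl]oxy}silane | C=C(C)/C=C/O[Si](C)(C)C(C)(C)C | intermediate
15 | (2E,5S,6S,8E,10E)-11-[dimethyl(phenyl)silyl]-5-hydroxy-3,7,7-trimethyl-6-(naphthalen-2-ylmethoxy)dodeca-2,8,10-trienal | O=C/C=C(\C)C[C@H](O)[C@@H](OCc1ccc2ccccc2c1)C(C)(C)/C=C/C=C(\C)[Si](C)(C)c1ccccc1 | intermediate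
16 | chloro(methyl)aluminium alkoxide of 15 (aluminium on the chain C5 oxygen) | O=C/C=C(\C)C[C@H](O[Al](C)Cl)[C@@H](OCc1ccc2ccccc2c1)C(C)(C)/C=C/C=C(\C)[Si](C)(C)c1ccccc1 | intermediate (not isolated)
17 | (2S,3S,5S,8R,9R,10R)-8-[dimethyl(phenyl)silyl]-2-hydroxy-3-(naphthalen-2-ylmethoxy)drim-6-en-11-al, trans-fused | c1ccc2cc(CO[C@@H]3[C@@H](O)C[C@@]4(C)[C@H](C=O)[C@](C)([Si](C)(C)c5ccccc5)C=C[C@@H]4C3(C)C)ccc2c1 | intermediate
18 | (2S,3S,5S,8R,9R,10R)-8-[dimethyl(phenyl)silyl]-3-(naphthalen-2-ylmethoxy)drim-6-ene-2,11-diol | c1ccc2cc(CO[C@@H]3[C@@H](O)C[C@@]4(C)[C@H](CO)[C@](C)([Si](C)(C)c5ccccc5)C=C[C@@H]4C3(C)C)ccc2c1 | intermediate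
19 | (2S,3S,5S,9R,10R)-3-(naphthalen-2-ylmethoxy)drim-7-ene-2,11-diol | c1ccc2cc(CO[C@@H]3[C@@H](O)C[C@@]4(C)[C@H](CO)C(C)=CC[C@@H]4C3(C)C)ccc2c1 | intermediate
20 | umbelliferone, 7-hydroxy-2H-chromen-2-one | O=c1ccc2ccc(O)cc2o1 | starting material
21 | 7-{[(2S,3S,5S,9R,10R)-2-hydroxy-3-(naphthalen-2-ylmethoxy)drim-7-en-11-yl]oxy}-2H-chromen-2-one | c1ccc2cc(CO[C@@H]3[C@@H](O)C[C@@]4(C)[C@H](COc5ccc6ccc(=O)oc6c5)C(C)=CC[C@@H]4C3(C)C)ccc2c1 | intermediate
22 | 7-{[(3S,5S,9R,10R)-3-(naphthalen-2-ylmethoxy)-2-oxodrim-7-en-11-yl]oxy}-2H-chromen-2-one | c1ccc2cc(CO[C@@H]3C(=O)C[C@@]4(C)[C@H](COc5ccc6ccc(=O)oc6c5)C(C)=CC[C@@H]4C3(C)C)ccc2c1 | intermediate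
23 | 7-{[(3S,5S,9R,10R)-3-hydroxy-2-oxodrim-7-en-11-yl]oxy}-2H-chromen-2-one | O[C@@H]1C(=O)C[C@@]2(C)[C@H](COc3ccc4ccc(=O)oc4c3)C(C)=CC[C@@H]2C1(C)C | intermediate
24 | angelic acid, (2Z)-2-methylbut-2-enoic acid | C/C=C(/C)C(=O)O | starting material
25 | (2Z)-2-methylbut-2-enoic 2,4,6-trichlorobenzoic anhydride | C/C=C(/C)C(=O)OC(=O)c1c(Cl)cc(Cl)cc1Cl | intermediate (not isolated)
26 | (3S,5S,9R,10R)-2-oxo-11-[(2-oxo-2H-chromen-7-yl)oxy]drim-7-en-3-yl (2Z)-2-methylbut-2-enoate, CNP0111364.1 | C/C=C(/C)C(=O)O[C@@H]1C(=O)C[C@@]2(C)[C@H](COc3ccc4ccc(=O)oc4c3)C(C)=CC[C@@H]2C1(C)C | target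

**Step count and risks**

Total step count: 18. Longest linear sequence: 14 steps (steps 4, 5, 6, 7, 8, 9, 11, 12, 13, 14, 15, 16, 17, 18).

Steps most likely to fail:

Step 12 (cycloaddition). The ring closure may be too slow, because the diene terminus C8 is fully substituted (its methyl sits inside) and the dienophile is β,β-disubstituted; decomposition, vinylogous elimination of the C2 oxygen or exo closure to the cis-fused decalin could then compete. The fallback replaces the neutral enal by a cationic dienophile. Setting out from 15, excess 1,2-bis(trimethylsilyloxy)ethane with catalytic Me3SiOTf in CH2Cl2 at −78 °C should give the O-silylated dienyl dioxolane F1. Further Me3SiOTf in the presence of 2,6-di-tert-butyl-4-methylpyridine opens the dioxolane to an alkoxyallyl cation, which should undergo the ionic Diels–Alder reaction at low temperature to the cycloadduct dioxolane F2. Pyridinium p-toluenesulfonate in wet acetone removes the dioxolane and the trimethylsilyl ether, and the route is rejoined at 17.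

Step 15 (aryl ether). Displacement at the β-branched C11, next to the quaternary C10, may be slow, so that the activated alcohol is lost by elimination or the reagents are consumed unproductively at the C2 hydroxyl. The fallback forms the C–O bond at the arene instead of at C11. Setting out from 19, a palladium-catalysed C–O cross-coupling with 7-bromocoumarin ([Pd(allyl)Cl]2, a bulky di-tert-butyl(biaryl)phosphine ligand, Cs2CO3, toluene, 80 °C) should arylate the primary alcohol selectively and give 21 directly; no new compound is made (F0).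

Step 18 (angelate). Acyl transfer to the hindered C3 hydroxyl is slow, so Z-to-E isomerisation of the angeloyl unit or base-induced migration of the acyloin carbonyl may occur. The fallback builds the Z-alkene on the ester. Setting out from 23, esterification with 2-[bis(2,2,2-trifluoroethoxy)phosphoryl]propanoic acid (N,N'-dicyclohexylcarbodiimide, catalytic 4-dimethylaminopyridine, CH2Cl2) should give the phosphonopropanoate ester F3. A Still–Gennari olefination with acetaldehyde (KN(SiMe3)2, 18-crown-6, THF, −78 °C) then forms the Z-trisubstituted alkene and arrives at 26.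

**Further compounds**

F1 | step 12 | 2-{(1E,4S,5S,7E,9E)-10-[dimethyl(phenyl)silyl]-2,6,6-trimethyl-5-(naphthalen-2-ylmethoxy)-4-(trimethylsilyloxy)undeca-1,7,9-trien-1-yl}-1,3-dioxolane | C3(OCCO3)/C=C(\C)C[C@H](O[Si](C)(C)C)[C@@H](OCc1ccc2ccccc2c1)C(C)(C)/C=C/C=C(\C)[Si](C)(C)c1ccccc1
F2 | step 12 | 2-[(2S,3S,5S,8R,9R,10R)-8-[dimethyl(phenyl)silyl]-3-(naphthalen-2-ylmethoxy)-2-(trimethylsilyloxy)-11-nordrim-6-en-9-yl]-1,3-dioxolane (ethylene acetal of 17 with the C2 hydroxyl silylated) | c1ccc2cc(CO[C@@H]3[C@@H](O[Si](C)(C)C)C[C@@]4(C)[C@H](C5OCCO5)[C@](C)([Si](C)(C)c6ccccc6)C=C[C@@H]4C3(C)C)ccc2c1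
F0 | step 15 | none | none
F3 | step 18 | (3S,5S,9R,10R)-2-oxo-11-[(2-oxo-2H-chromen-7-yl)oxy]drim-7-en-3-yl 2-[bis(2,2,2-trifluoroethoxy)phosphoryl]propanoate (both epimers at the phosphorus-bearing carbon) | CC(C(=O)O[C@@H]1C(=O)C[C@@]2(C)[C@H](COc3ccc4ccc(=O)oc4c3)C(C)=CC[C@@H]2C1(C)C)P(=O)(OCC(F)(F)F)OCC(F)(F)F
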